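A shortfall in a mass balance is easily booked as a fixed loss, and that is the pitfall here: in two earlier flasks the target and substrate readings do not add up to the charge.

| setting | gamma | theta | north-east | south | north-west | north | south-east |
|---|---|---|---|---|---|---|---|
| substrate | 0.015 M | 0.015 M | 0.015 M | 0.040 M | 0.12 M | 0.40 M | 1.2 M |
| catalyst | 7.4 mM | 5.5 mM | 11 mM | 11 mM | 11 mM | 11 mM | 11 mM |
| remark | run made earlier | run made earlier |  |  |  |  |  |
| time |  |  | 1.5 h | 1.5 h | 1.5 h | 1.5 h | 1.5 h |

| run | time / min | target / % | substrate / % |
|---|---|---|---|
| gamma | 1.33 | 28.2 | 70.7 |
| gamma | 2.50 | 44.2 | 52.2 |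
| gamma | 5.00 | 63.2 | 32.7 |
| gamma | 10.0 | 74.3 | 18.0 |
| gamma | 20.0 | 75.4 | 15.7 |
| theta | 4.00 | 57.9 | 39.0 |
| theta | 8.00 | 72.6 | 22.6 |
| theta | 10.0 | 75.7 | 19.0 |
| theta | 15.0 | 76.2 | 16.5 |
| theta | 20.0 | 75.8 | 15.1 |

(readings scatter by 0.5 percentage points)

- a reading or a percentage of target counts all its forms, free or not
- the concentration of target that is asked is that of its free form alone
- "hardly changes" means that all values lie within two and a half points (for a concentration: within two and a half percent of the largest)
- a reading of substrate is of its free form alone

- [target] (only what is free in solution) at the end for north-east, south, north-west, north, south-east, in this order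
- how the row runs (rises all the way / rises, then falls / hardly changes / falls, then rises / falls all the way)

At 20.0 min in the theta run, 9.10% of the charge is missing. This missing share, the part of the charge found in neither the target nor the substrate reading, is 8.90% at the same time in the gamma run. But both runs hold 0.015 M of substrate, so they cannot tell an amount from a share.

Two views follow. The first says the shortfall is a fixed amount, 1.36 mM, which at 1.2 M would be 0.114% of the charge. The second, mine, says the share stays put as the charge grows.

My reckoning takes two rounds. Target is 0.834 of what the two theta readings find. Putting the missing share back in gives 0.758 of the charge, so 0.0114 M in north-east and 0.910 M in south-east. The reading counts bound target too, so I count that as free.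

The forecast takes the first side, with “a small, possibly fixed, sink”: 0.0113 M, 0.031 M, 0.095 M, 0.32 M and 0.96 M, and the row rises all the way.

The simulation gives 0.0105 M, 0.0280 M, 0.0833 M, 0.270 M and 0.755 M, and the row rises all the way.

    target ⇌ isomer of the product (K = 0.190, k = 5.50 × 10⁻⁵ /s)
    isomer of the product + catalyst ⇌ substrate + catalyst, rate k2*[catalyst]*[isomer of the product] forward; the back reaction follows from the equilibrium constant (k = 0.0390 /M/s)
    catalyst + target ⇌ idle complex (K = 53.0 /M, k = 4.40 × 10⁻⁴ /M/s)
    substrate + target ⇌ idle adduct, settled at all times (K = 0.590 /M)
    substrate ⇌ target (K = 4.80, k = 0.00430 /s)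

Counted from the target and substrate percentages at the end, the missing share is 13.4% in north-east and 17.4% in south-east, against the 9.10% read in the theta run, and that is 2.01 mM against 0.209 M, so the fixed amount loses. My own south-east figure of 0.910 M also stood above the simulation's 0.755 M. The fixed amount keeps the charge of the earlier runs, 0.015 M, where amount and share are one statement. In north-east, the step between substrate and target, taken alone, had a relaxation half-life of 2.22 min, shorter than the 0.559 h of the step between target and isomer of the product, taken alone, and at 0.750 h substrate stood at 14.8% and isomer of the product at 12.6%. Meanwhile in north-east the step to idle complex, taken alone, had a longer relaxation half-life still, 10.9 h at the asked time, and idle complex grew from 1.20% of the catalyst at 0.750 h to 2.40% at 1.50 h.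

The earlier runs and the new flask were computed with made-up constants; scatter was added.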